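Count the G.

| flask | D | G | X | temperature | remark | time |
|---|---|---|---|---|---|---|
| dawn | 0.20 M | 0.22 M | 0.40 M | −20 °C | the very flask that is asked about, followed so far |  |
| autumn | 0.40 M | 0.22 M | 0.40 M | −14 °C | run made earlier |  |
| flask | 0.20 M | 0.220 M | 0.400 M | −20 °C |  | 3.0 h |

| run | time / min | L / % | D / % |
|---|---|---|---|
| dawn | 6.00 | 45.8 | 15.8 |
| dawn | 15.0 | 45.9 | 5.1 |
| dawn | 30.0 | 45.8 | 0.8 |
| dawn | 50.0 | 45.8 | 0.6 |
| dawn | 60.0 | 45.1 | 0.2 |
| dawn | 80.0 | 46.0 | 0 |
| dawn | 120 | 45.6 | 0 |
| autumn | 0.333 | 13.5 | 59.8 |
| autumn | 0.500 | 15.3 | 55.6 |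
| autumn | 0.667 | 15.7 | 53.0 |
| autumn | 1.00 | 16.1 | 49.1 |
| autumn | 1.50 | 15.7 | 44.3 |
| autumn | 2.50 | 15.7 | 36.2 |
| autumn | 4.00 | 16.7 | 27.6 |

(readings scatter by 0.3 percentage points)

* L, in percent of the D first charged, at 3.0 h
* the remedy with the largest gain of L, or "none" below 2 percentage points (Wednesday's / Sunday's / Monday's / Friday's / none)
* L present, in percent of the D first charged, after Sunday's
* L present, in percent of the D first charged, after Monday's

- Wednesday's: change nothing and wait 6.0 h more
- Sunday's: at 3.0 h add G, 100% of the amount charged, then wait 6.0 h
- Monday's: at 3.0 h take out 90% of the X then present, then wait 6.0 h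
- Friday's: at 3.0 h raise the temperature by 10 K, then wait 6.0 h

- the volume of additions can be left aside
- the numbers in the tables scatter by 0.3 percentage points (one standard deviation)

Each exchange on a D spends one G, and L carries two exchanges. G charged per D charged in the dawn flask is 110%, the G budget. Start with the main step alone, D going straight to L: two G per L, G as limiting reagent, and the budget buys 55.0% of L.

The dawn readings stand lower, at 45.6% after 120 min, and L is flat from the first reading on, with D still at 15.8%. So add a second process. The first exchange is a step of its own and gives Q, a complex with one exchanged, which then competes with D for G. With G taken as zero, the budget equals two L plus Q, so the last dawn reading puts Q at 18.8%, and L stands 9.4 percentage points below what the budget buys.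

Then the rest: D keeps falling after L has stopped, down to 0% in the dawn run. That loss spends no G, so the balance stands, and the reckoning here puts L at 3.0 h at 45.6%. Waiting, taking out X and warming add no G. Sunday's adds 110%, more than Q can take, so L should reach L plus Q, 64.4%, as long as Q has stayed.

The forecast gives 45.7% now, Sunday's as best, 64.3% after Sunday's and 45.7% after Monday's, and holds that “Waiting, removing X or warming gives nothing”. Its Sunday figure differs from the one here because it starts from L at 45.7%.

The flask gives 45.6%, then 64.4% after Sunday's, a gain of 19 points, and 45.6% after Monday's. Friday's brings 0 points.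

    D + G → X + Q (k = 0.143 /M/s, Ea = 48.0 kJ/mol)
    Q + G → X + L (k = 0.299 /M/s, Ea = 44.0 kJ/mol)
    X + D → E (k = 0.00359 /M/s, Ea = 47.0 kJ/mol)
    (constants at −20 °C)

The using up of G is the main reason for L at 45.6% in this flask, where Q stands at 18.8% against 18.8% from the budget. Taking away the step X + D to E changes L by −1.4 points. The neighbour flask with 0.050 M of D has a budget of 440%, and its L of 94.1%, with Q at 0%, should leave 57.2% of its own G. That neighbour flask keeps 57%.

Readings and results are simulated on assumed constants, noise included.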